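## Retrosynthetic overview

1. Dinklagin A (11) ⇒ global desilylation of the 4‑silyloxy‑2H‑chromene 10; no ring is formed after the key coupling.
2. Key bond C2–C1′ (ring C to ring B): chromone 6 is turned on nickel into a 1‑silyloxyallyl (homoenolate) nucleophile at C2 and joined to the electrophilic carbon of aryl bromide 9 under a chiral ligand, which sets 2S directly.
3. Chromone 6 (ring C) ⇒ acetophenone 4 plus one carbon from an amide acetal; 4 ⇒ C5‑prenylation and 4‑O‑silylation of 2,4‑dihydroxyacetophenone 1 (ring A bought).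
4. Bromide 9 ⇒ 4‑bromophenol 7 + 3‑methylbut‑2‑enal 8 (ring B bought, dimethylpyran ring D by condensation and oxa‑6π electrocyclisation).
5. Ring order: ring C (step 3) and ring D (step 4) are built independently, then united in step 5.

Assumption: the sense of induction of the nickel/bis(oxazoline) catalyst cannot be predicted with certainty; the (S,S)‑ligand is written, and the (R,R)‑antipode is used if that is the one that gives the 2S product.
Assumption: silylating agents, the amide acetal and similar reagents are given by name and SMILES in the steps and are not numbered.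

## Route

Step 1
Reactants: 1 2,4‑dihydroxyacetophenone; 2 2‑methylbut‑3‑en‑2‑ol
Product: 3 1‑[2,4‑dihydroxy‑5‑(3‑methylbut‑2‑en‑1‑yl)phenyl]ethan‑1‑one
Conditions: BF3·OEt2 (0.5 equiv), 1,4‑dioxane, rt, 12 h; chromatography
Reagents that add atoms: none
Why: Friedel–Crafts C‑prenylation in which the BF3‑generated prenyl cation attacks C5 (ortho to the 4‑OH, para to the 2‑OH, the less hindered activated position), expected in modest yield (about 30%) with the C3 isomer removed by chromatography.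

Step 2
Reactants: 3 1‑[2,4‑dihydroxy‑5‑(3‑methylbut‑2‑en‑1‑yl)phenyl]ethan‑1‑one
Product: 4 1‑[2‑hydroxy‑5‑(3‑methylbut‑2‑en‑1‑yl)‑4‑(triisopropylsilyloxy)phenyl]ethan‑1‑one
Conditions: i‑Pr3SiCl (1.1 equiv), imidazole (2 equiv), CH2Cl2, 0 °C → rt
Reagents that add atoms: chlorotriisopropylsilane, CC(C)[Si](Cl)(C(C)C)C(C)C
Why: Selective silyl ether formation, because the 2‑OH is locked in a hydrogen bond to the ketone and only the free 4‑OH is silylated.

Step 3
Reactants: 4 1‑[2‑hydroxy‑5‑(3‑methylbut‑2‑en‑1‑yl)‑4‑(triisopropylsilyloxy)phenyl]ethan‑1‑one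
Product: 6 6‑(3‑methylbut‑2‑en‑1‑yl)‑7‑(triisopropylsilyloxy)‑4H‑chromen‑4‑one, via enaminone 5 (not isolated)
Conditions: Me2NCH(OMe)2 (1.5 equiv), toluene, 90 °C; then 2 M aq HCl, CH2Cl2, rt
Reagents that add atoms: N,N‑dimethylformamide dimethyl acetal, COC(OC)N(C)C
Why: Enaminone chromone synthesis: the methyl ketone condenses with the amide acetal, then acid promotes intramolecular oxa‑Michael addition of the 2‑OH and loss of dimethylamine, conditions mild enough for the prenyl group and the aryl silyl ether.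

Step 4
Reactants: 7 4‑bromophenol; 8 3‑methylbut‑2‑enal
Product: 9 6‑bromo‑2,2‑dimethyl‑2H‑chromene
Conditions: PhB(OH)2 (1 equiv, recovered), AcOH, toluene, reflux, Dean–Stark
Reagents that add atoms: none
Why: Phenylboronic acid‑templated ortho‑condensation of the phenol with the enal, followed by loss of water to an ortho‑quinone methide that closes by oxa‑6π electrocyclisation to the 2H‑chromene.

Step 5
Reactants: 6 6‑(3‑methylbut‑2‑en‑1‑yl)‑7‑(triisopropylsilyloxy)‑4H‑chromen‑4‑one; 9 6‑bromo‑2,2‑dimethyl‑2H‑chromene (1.5 equiv)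
Product: 11 Dinklagin A [(2S)‑2‑(2,2‑dimethyl‑2H‑chromen‑6‑yl)‑7‑hydroxy‑6‑(3‑methylbut‑2‑en‑1‑yl)‑2,3‑dihydro‑4H‑chromen‑4‑one], via bis‑silyl enol ether 10 (not isolated)
Conditions: NiBr2·MeOCH2CH2OMe (10 mol%), (4S,4′S)‑4,4′‑diisopropyl‑2,2′‑bi(2‑oxazoline) (12 mol%), Mn powder (3 equiv), Et3SiCl (1.5 equiv), DMA, rt, dark; filter, concentrate; then Bu4NF/AcOH (1:1, 3 equiv), THF, 0 °C
Reagents that add atoms: chlorotriethylsilane, CC[Si](Cl)(CC)CC (its Et3Si group is carried only in intermediate 10 and is removed again before 11)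
Why: Proposed new method: zerovalent nickel bound to the chromone C2=C3 bond is O‑silylated by Et3SiCl (formal oxidative addition of the 4‑silyloxybenzopyrylium chloride) to give a ligand‑bound η3‑1‑silyloxyallyl divalent nickel species, a catalytic homoenolate in which the normally electrophilic C2 is the nucleophile; Mn reduces it, bromide 9 adds oxidatively, and reductive elimination at the allyl terminus remote from OSiEt3 forms C2–C1′ on the face dictated by the chiral bis(oxazoline), setting 2S; the product stays locked as silyl enol ether 10 until acetic acid‑buffered fluoride removes both silyl groups without retro‑oxa‑Michael racemisation; the closest known reaction type is the racemic nickel‑catalysed reductive conjugate arylation of enones with aryl halides, a chlorosilane and Mn via silyloxyallyl‑nickel intermediates, together with enantioselective nickel‑catalysed arylation of benzopyrylium ions.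

## Compound list

1 | 2,4‑dihydroxyacetophenone | CC(=O)c1ccc(O)cc1O | starting material
2 | 2‑methylbut‑3‑en‑2‑ol | CC(C)(O)C=C | starting material
3 | 1‑[2,4‑dihydroxy‑5‑(3‑methylbut‑2‑en‑1‑yl)phenyl]ethan‑1‑one | CC(=O)c1cc(CC=C(C)C)c(O)cc1O | intermediate
4 | 1‑[2‑hydroxy‑5‑(3‑methylbut‑2‑en‑1‑yl)‑4‑(triisopropylsilyloxy)phenyl]ethan‑1‑one | CC(=O)c1cc(CC=C(C)C)c(O[Si](C(C)C)(C(C)C)C(C)C)cc1O | intermediate
5 | (E)‑3‑(dimethylamino)‑1‑[2‑hydroxy‑5‑(3‑methylbut‑2‑en‑1‑yl)‑4‑(triisopropylsilyloxy)phenyl]prop‑2‑en‑1‑one (enaminone) | CN(C)/C=C/C(=O)c1cc(CC=C(C)C)c(O[Si](C(C)C)(C(C)C)C(C)C)cc1O | intermediate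
6 | 6‑(3‑methylbut‑2‑en‑1‑yl)‑7‑(triisopropylsilyloxy)‑4H‑chromen‑4‑one | O=c1ccoc2cc(O[Si](C(C)C)(C(C)C)C(C)C)c(CC=C(C)C)cc12 | intermediate
7 | 4‑bromophenol | Oc1ccc(Br)cc1 | starting material
8 | 3‑methylbut‑2‑enal | CC(C)=CC=O | starting material
9 | 6‑bromo‑2,2‑dimethyl‑2H‑chromene | CC1(C)C=Cc2cc(Br)ccc2O1 | intermediate
10 | (2S)‑2‑(2,2‑dimethyl‑2H‑chromen‑6‑yl)‑6‑(3‑methylbut‑2‑en‑1‑yl)‑4‑(triethylsilyloxy)‑7‑(triisopropylsilyloxy)‑2H‑chromene (bis‑silyl enol ether) | CC(C)=CCc1cc2c(cc1O[Si](C(C)C)(C(C)C)C(C)C)O[C@H](c1ccc3c(c1)C=CC(C)(C)O3)C=C2O[Si](CC)(CC)CC | intermediate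
11 | Dinklagin A, (2S)‑2‑(2,2‑dimethyl‑2H‑chromen‑6‑yl)‑7‑hydroxy‑6‑(3‑methylbut‑2‑en‑1‑yl)‑2,3‑dihydro‑4H‑chromen‑4‑one | CC(C)=CCc1cc2c(cc1O)O[C@H](c1ccc3c(c1)C=CC(C)(C)O3)CC2=O | target

## Step count and risks

Total step count: 5. Longest linear sequence: 4 (steps 1, 2, 3 and 5); step 4 is a one‑step branch.

Steps most likely to fail, with fallbacks:

- **Step 5 (nickel homoenolate arylation; yield, ee and chromone reactivity are untested).** The fallback sets out from chromone 6 and bromide 9 and comes back at target 11. The homoenolate is made and isolated as a boron reagent instead of being generated on nickel. Copper‑catalysed enantioselective conjugate borylation of 6 (CuCl, NaOt‑Bu, a chiral Josiphos‑type bisphosphine, B2pin2, MeOH, THF, 0 °C) gives the β‑boryl ketone (2S)‑6‑(3‑methylbut‑2‑en‑1‑yl)‑2‑(4,4,5,5‑tetramethyl‑1,3,2‑dioxaborolan‑2‑yl)‑7‑(triisopropylsilyloxy)chroman‑4‑one F1. Stereospecific Suzuki–Miyaura coupling of this boron homoenolate with 9 (Pd(OAc)2, RuPhos, K2CO3, toluene/H2O, 70 °C) is expected to go with inversion at carbon through the carbonyl‑chelated boronate. It gives (2S)‑2‑(2,2‑dimethyl‑2H‑chromen‑6‑yl)‑6‑(3‑methylbut‑2‑en‑1‑yl)‑7‑(triisopropylsilyloxy)chroman‑4‑one F2, and Bu4NF/AcOH in THF at 0 °C then gives 11. If the coupling proves to go with retention, the borylation is run with the other ligand antipode.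

- **Step 1 (regioselectivity and yield of the direct C‑prenylation).** The fallback sets out from 1 and comes back at 4, bypassing 3. Bromination of 1 with N‑bromosuccinimide (MeCN, 0 °C) fixes the position as 1‑(5‑bromo‑2,4‑dihydroxyphenyl)ethan‑1‑one F3. Silylation (i‑Pr3SiCl, imidazole, CH2Cl2) gives 1‑[5‑bromo‑2‑hydroxy‑4‑(triisopropylsilyloxy)phenyl]ethan‑1‑one F4. Stille coupling with tributyl(3‑methylbut‑2‑en‑1‑yl)stannane (Pd(PPh3)4, DMF, 90 °C) then installs the linear prenyl group and delivers 4.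

- **Step 4 (chromene formation from an electron‑poor phenol).** The fallback sets out from 7 and comes back at 9. O‑Alkylation of 7 with 3‑chloro‑3‑methylbut‑1‑yne (K2CO3, KI, cat. CuI, acetone, reflux) gives 1‑bromo‑4‑[(2‑methylbut‑3‑yn‑2‑yl)oxy]benzene F5. Heating in N,N‑diethylaniline at 190 °C (aryl propargyl ether Claisen rearrangement, 1,5‑hydrogen shift, oxa‑6π electrocyclisation) gives 9.

Further compounds
F1 | step 5 | (2S)‑6‑(3‑methylbut‑2‑en‑1‑yl)‑2‑(4,4,5,5‑tetramethyl‑1,3,2‑dioxaborolan‑2‑yl)‑7‑(triisopropylsilyloxy)chroman‑4‑one | CC(C)=CCc1cc2c(cc1O[Si](C(C)C)(C(C)C)C(C)C)O[C@@H](B1OC(C)(C)C(C)(C)O1)CC2=O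
F2 | step 5 | (2S)‑2‑(2,2‑dimethyl‑2H‑chromen‑6‑yl)‑6‑(3‑methylbut‑2‑en‑1‑yl)‑7‑(triisopropylsilyloxy)chroman‑4‑one | CC(C)=CCc1cc2c(cc1O[Si](C(C)C)(C(C)C)C(C)C)O[C@H](c1ccc3c(c1)C=CC(C)(C)O3)CC2=O
F3 | step 1 | 1‑(5‑bromo‑2,4‑dihydroxyphenyl)ethan‑1‑one | CC(=O)c1cc(Br)c(O)cc1O
F4 | step 1 | 1‑[5‑bromo‑2‑hydroxy‑4‑(triisopropylsilyloxy)phenyl]ethan‑1‑one | CC(=O)c1cc(Br)c(O[Si](C(C)C)(C(C)C)C(C)C)cc1O
F5 | step 4 | 1‑bromo‑4‑[(2‑methylbut‑3‑yn‑2‑yl)oxy]benzene | C#CC(C)(C)Oc1ccc(Br)cc1
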